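**Retrosynthetic overview**

1. Target 43 ⇐ hydrogenolysis of five benzyl ethers (42) ⇐ oxidation of the benzylic carbinol beside ring A (41; ring A = the guaiacyl ring of the ketone, ring B = the central 2-hydroxy-3-methoxyphenyl ring) ⇐ trans-lactone 40 by loss of a CO2Me group from lactone C3 of 39.
2. 39 ⇐ three-component union. The benzylic CH2 on lactone C4 stands 1,3 to the enolizable lactone α-carbon C3, so CH2/C4/C3 are folded into a cyclopropane fused to the γ-lactone (35, a 3-oxabicyclo[3.1.0]hexan-2-one whose C3 is activated by the lactone C=O and a removable CO2Me). The ring-B carbon para to the phenolic oxygen, as ArMgBr/CuI from bromide 14, opens it at CH2; the C3 enolate set free is benzylated in the same flask by bromide 30.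
3. 14 and 30 ⇐ the two enantiomeric Evans syn-aldol adducts of one ring-B arylacetic acid (from 2-allyl-6-methoxyphenol) with O-benzylvanillin. The (R)-auxiliary series is silylated, reduced and benzylated; the (S)-auxiliary series is reduced and closed under acid to the trans-dihydrobenzofuran.
4. Order of ring formation: aromatic rings are bought; the dihydrofuran ring is closed by C2–O bond formation (step 14); cyclopropane and lactone form in one cascade from dimethyl malonate and (R)-epichlorohydrin (step 18, fixes lactone C4); the cyclopropane is opened in step 19.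

Key step: step 19

Remark on the chemistry: the hydroxyl-bearing carbon made in each aldol step does not survive into the target (ionized in step 14, oxidized in step 22), so only the aryl-bearing carbon must be controlled there. Organometallic species are drawn as monomers and alkoxide intermediates in neutral form.

**Route**

Step 1
Reactants: 1 2-allyl-6-methoxyphenol
Product: 2 2-allyl-4-bromo-6-methoxyphenol
Conditions: NBS (1.0 eq), MeCN, 0 °C
Reagents that add atoms: N-bromosuccinimide, O=C1CCC(=O)N1Br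
Why: Electrophilic aromatic bromination goes para to the free phenol, the only strongly activated open position because both ortho positions carry allyl and OMe, and the cold uncatalysed conditions should spare the allyl group.

Step 2
Reactants: 2 2-allyl-4-bromo-6-methoxyphenol
Product: 3 1-allyl-2-(benzyloxy)-5-bromo-3-methoxybenzene
Conditions: BnBr, K2CO3, DMF, rt
Reagents that add atoms: benzyl bromide, BrCc1ccccc1
Why: Williamson O-alkylation of the phenoxide (SN2 on benzyl bromide) protects the ring-B phenol as a benzyl ether that lasts until the final hydrogenolysis.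

Step 3
Reactants: 3 1-allyl-2-(benzyloxy)-5-bromo-3-methoxybenzene
Product: 5 2-[2-(benzyloxy)-5-bromo-3-methoxyphenyl]acetic acid, via arylacetaldehyde 4 (not isolated)
Conditions: O3, CH2Cl2, −78 °C; Me2S, −78 °C→rt; then NaClO2, NaH2PO4, 2-methyl-2-butene, t-BuOH/H2O, 0 °C→rt
Reagents that add atoms: ozone, [O-][O+]=O; sodium chlorite NaClO2, [Na+].[O-]Cl=O
Why: Ozonolysis cleaves the terminal alkene much faster than the brominated arene, and the crude arylacetaldehyde is oxidized at once by the Pinnick oxidation, whose buffered chlorite conditions tolerate benzyl ether and aryl bromide.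

Step 4
Reactants: 5 2-[2-(benzyloxy)-5-bromo-3-methoxyphenyl]acetic acid; 6 (R)-4-benzyl-1,3-oxazolidin-2-one
Product: 8 (4R)-4-benzyl-3-{2-[2-(benzyloxy)-5-bromo-3-methoxyphenyl]acetyl}-1,3-oxazolidin-2-one, via mixed pivalic anhydride 7 (not isolated)
Conditions: PivCl, Et3N, THF, −20 °C; then LiCl, 6, −20 °C→rt
Reagents that add atoms: none
Why: The pivaloyl mixed anhydride acylates the oxazolidinone nitrogen at the less hindered arylacetyl carbonyl under LiCl/Et3N activation (N-acylation of a chiral auxiliary).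

Step 5
Reactants: 8 (R)-arylacetyl oxazolidinone; 9 4-(benzyloxy)-3-methoxybenzaldehyde
Product: 11 (4R)-4-benzyl-3-[(2R,3R)-2-[2-(benzyloxy)-5-bromo-3-methoxyphenyl]-3-[4-(benzyloxy)-3-methoxyphenyl]-3-hydroxypropanoyl]-1,3-oxazolidin-2-one, via boron enolate 10 (not isolated)
Conditions: Bu2BOTf, i-Pr2NEt, CH2Cl2, −78→0 °C; 9, −78→0 °C; H2O2, MeOH, pH 7 buffer, 0 °C
Reagents that add atoms: none
Why: Evans syn-aldol reaction, in which the Z-dibutylboron enolate 10 adds to the aldehyde through a chair Zimmerman–Traxler transition state on the face away from the auxiliary benzyl group, setting the aryl-bearing carbon as 2R (the future S centre of the ketone unit) and the carbinol as 3R.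

Step 6
Reactants: 11 (2R,3R)-aldol adduct
Product: 12 (4R)-4-benzyl-3-[(2R,3R)-2-[2-(benzyloxy)-5-bromo-3-methoxyphenyl]-3-[4-(benzyloxy)-3-methoxyphenyl]-3-[(tert-butyldimethylsilyl)oxy]propanoyl]-1,3-oxazolidin-2-one
Conditions: TBSOTf, 2,6-lutidine, CH2Cl2, −78→0 °C
Reagents that add atoms: tert-butyldimethylsilyl triflate, CC(C)(C)[Si](C)(C)OS(=O)(=O)C(F)(F)F
Why: Silyl triflate/lutidine silylation protects the hindered benzylic hydroxyl without retro-aldol cleavage because no free alkoxide is formed.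

Step 7
Reactants: 12 silylated aldol adduct
Product: 13 (2S,3R)-2-[2-(benzyloxy)-5-bromo-3-methoxyphenyl]-3-[4-(benzyloxy)-3-methoxyphenyl]-3-[(tert-butyldimethylsilyl)oxy]propan-1-ol
Conditions: LiBH4, MeOH (1 eq), THF, 0 °C
Reagents that add atoms: none
Why: LiBH4 reduces the exocyclic imide carbonyl selectively (reductive removal of the auxiliary), giving the primary alcohol and returning the oxazolidinone without touching either stereocentre.

Step 8
Reactants: 13 primary alcohol
Product: 14 [(1R,2S)-3-(benzyloxy)-2-[2-(benzyloxy)-5-bromo-3-methoxyphenyl]-1-[4-(benzyloxy)-3-methoxyphenyl]propoxy](tert-butyl)dimethylsilane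
Conditions: 2-benzyloxy-1-methylpyridinium triflate, MgO, PhCF3, 85 °C
Reagents that add atoms: 2-benzyloxy-1-methylpyridinium triflate, C[n+]1ccccc1OCc1ccccc1.[O-]S(=O)(=O)C(F)(F)F
Why: Benzyl transfer from the neutral pyridinium salt (SN1-type benzylation buffered by MgO) etherifies the primary alcohol without forming the alkoxide that would trigger 1,3-silyl migration.

Step 9
Reactants: 2 2-allyl-4-bromo-6-methoxyphenol
Product: 15 1-allyl-5-bromo-3-methoxy-2-(methoxymethoxy)benzene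
Conditions: MOMCl, i-Pr2NEt, CH2Cl2, 0 °C→rt
Reagents that add atoms: chloromethyl methyl ether, COCCl
Why: O-Alkylation of the phenol gives an acetal protecting group that survives the boron aldol and hydride steps but leaves under the acid used for ring closure in step 14.

Step 10
Reactants: 15 1-allyl-5-bromo-3-methoxy-2-(methoxymethoxy)benzene
Product: 17 2-[5-bromo-3-methoxy-2-(methoxymethoxy)phenyl]acetic acid, via arylacetaldehyde 16 (not isolated)
Conditions: O3, CH2Cl2, −78 °C; Me2S, −78 °C→rt; then NaClO2, NaH2PO4, 2-methyl-2-butene, t-BuOH/H2O, 0 °C→rt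
Reagents that add atoms: ozone, [O-][O+]=O; sodium chlorite NaClO2, [Na+].[O-]Cl=O
Why: Same ozonolysis/Pinnick oxidation sequence as in step 3, both stages being compatible with the acetal because the medium stays at the phosphate buffer pH.

Step 11
Reactants: 17 2-[5-bromo-3-methoxy-2-(methoxymethoxy)phenyl]acetic acid; 18 (S)-4-benzyl-1,3-oxazolidin-2-one
Product: 20 (4S)-4-benzyl-3-{2-[5-bromo-3-methoxy-2-(methoxymethoxy)phenyl]acetyl}-1,3-oxazolidin-2-one, via mixed pivalic anhydride 19 (not isolated)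
Conditions: PivCl, Et3N, THF, −20 °C; then LiCl, 18, −20 °C→rt
Reagents that add atoms: none
Why: Mixed-anhydride N-acylation as in step 4, now with the (S)-auxiliary that delivers the opposite configuration at the aryl-bearing carbon.

Step 12
Reactants: 20 (S)-arylacetyl oxazolidinone; 9 4-(benzyloxy)-3-methoxybenzaldehyde
Product: 22 (4S)-4-benzyl-3-[(2S,3S)-3-[4-(benzyloxy)-3-methoxyphenyl]-2-[5-bromo-3-methoxy-2-(methoxymethoxy)phenyl]-3-hydroxypropanoyl]-1,3-oxazolidin-2-one, via boron enolate 21 (not isolated)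
Conditions: Bu2BOTf, i-Pr2NEt, CH2Cl2, −78→0 °C; 9, −78→0 °C; H2O2, MeOH, pH 7 buffer, 0 °C
Reagents that add atoms: none
Why: Evans syn-aldol reaction as in step 5 with the enantiomeric auxiliary, so the Zimmerman–Traxler addition sets the aryl-bearing carbon as 2S (the future 3R centre of the dihydrobenzofuran).

Step 13
Reactants: 22 (2S,3S)-aldol adduct
Product: 23 (1S,2R)-1-[4-(benzyloxy)-3-methoxyphenyl]-2-[5-bromo-3-methoxy-2-(methoxymethoxy)phenyl]propane-1,3-diol
Conditions: LiBH4, MeOH (1 eq), THF, 0 °C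
Reagents that add atoms: none
Why: Reductive removal of the auxiliary with LiBH4 converts the imide into the primary alcohol and gives the 1,3-diol with both stereocentres intact.

Step 14
Reactants: 23 (1S,2R)-diol
Product: 25 [(2S,3R)-2-[4-(benzyloxy)-3-methoxyphenyl]-5-bromo-7-methoxy-2,3-dihydro-1-benzofuran-3-yl]methanol, via phenolic triol 24 (not isolated)
Conditions: HCl (0.5 M), MeOH, 45 °C
Reagents that add atoms: none
Why: Acidic methanol removes the acetal and ionizes the 4-alkoxybenzylic alcohol to a stabilized cation that the freed ortho-phenol captures (intramolecular SN1 etherification closing the five-membered ring), the reversible closure giving the favoured 2,3-trans ring so that C2 becomes S under control of the existing C3 centre.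

Step 15
Reactants: 25 dihydrobenzofuran alcohol
Product: 26 (2S,3R)-2-[4-(benzyloxy)-3-methoxyphenyl]-3-[(benzyloxy)methyl]-5-bromo-7-methoxy-2,3-dihydro-1-benzofuran
Conditions: NaH, BnBr, Bu4NI (cat.), THF/DMF, 0 °C→rt
Reagents that add atoms: benzyl bromide, BrCc1ccccc1
Why: Williamson etherification of the only hydroxyl group protects the primary alcohol so that later only the ketone-precursor carbinol is free at the oxidation stage.

Step 16
Reactants: 26 aryl bromide
Product: 29 [(2S,3R)-2-[4-(benzyloxy)-3-methoxyphenyl]-3-[(benzyloxy)methyl]-7-methoxy-2,3-dihydro-1-benzofuran-5-yl]methanol, via aryllithium 27 (not isolated), via aldehyde 28 (not isolated)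
Conditions: n-BuLi, THF, −78 °C; DMF, −78→0 °C; then MeOH, NaBH4, 0 °C
Reagents that add atoms: N,N-dimethylformamide, CN(C)C=O
Why: Bromine–lithium exchange at −78 °C is faster than any deprotonation, the aryllithium is formylated by DMF, and the aldehyde is reduced in the same flask by NaBH4 to the benzylic alcohol.

Step 17
Reactants: 29 benzylic alcohol
Product: 30 (2S,3R)-2-[4-(benzyloxy)-3-methoxyphenyl]-3-[(benzyloxy)methyl]-5-(bromomethyl)-7-methoxy-2,3-dihydro-1-benzofuran
Conditions: CBr4, PPh3, CH2Cl2, 0 °C; used at once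
Reagents that add atoms: carbon tetrabromide, BrC(Br)(Br)Br
Why: Appel bromination converts the benzylic alcohol into the bromide under neutral conditions that do not ionize the electron-rich benzylic position.

Step 18
Reactants: 31 dimethyl malonate; 32 (R)-epichlorohydrin
Product: 35 methyl (1S,5R)-2-oxo-3-oxabicyclo[3.1.0]hexane-1-carboxylate, via epoxy malonate 33 (not isolated), via cyclopropyl carbinol 34 (not isolated)
Conditions: NaOMe, MeOH, reflux
Reagents that add atoms: none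
Why: Alkylation/cyclopropanation/lactonization cascade in which the malonate anion opens the epoxide at CH2, the alkoxide re-closes onto the CH2Cl carbon, the malonate anion then opens the new epoxide at the stereogenic carbon with inversion (3-exo-tet) and the cis alkoxide lactonizes, transferring the epichlorohydrin configuration to the (1S,5R) bicycle.

Step 19
Reactants: 14 ring-B aryl bromide; 35 methyl (1S,5R)-2-oxo-3-oxabicyclo[3.1.0]hexane-1-carboxylate; 30 dihydrobenzofuranylmethyl bromide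
Product: 39 methyl (3R,4R)-3-{[(2S,3R)-2-[4-(benzyloxy)-3-methoxyphenyl]-3-[(benzyloxy)methyl]-7-methoxy-2,3-dihydro-1-benzofuran-5-yl]methyl}-4-{4-(benzyloxy)-3-[(1R,2S)-3-(benzyloxy)-1-[4-(benzyloxy)-3-methoxyphenyl]-1-[(tert-butyldimethylsilyl)oxy]propan-2-yl]-5-methoxybenzyl}-2-oxotetrahydrofuran-3-carboxylate, via aryllithium 36 (not isolated), via arylmagnesium bromide 37 (not isolated), via magnesium enolate 38 (not isolated)
Conditions: 14, t-BuLi (2.0 eq), Et2O/THF, −78 °C; MgBr2·OEt2, −78→−40 °C; CuI (20 mol%), 35 (1.15 eq), THF, −40→−20 °C; then 30 (1.1 eq), DMPU, −20 °C→rt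
Reagents that add atoms: none
Why: Br/Li exchange and transmetalation give ArMgBr 37, which with catalytic CuI forms an aryl-copper species (monovalent copper) that attacks the unsubstituted cyclopropane carbon C6 of 35 in an SN2-type homoconjugate addition, cleaving the C1–C6 bond to the chelated magnesium enolate 38, which is then C-benzylated by the reactive 4-alkoxybenzyl bromide 30. The closest known reaction types are the copper-catalysed Grignard ring opening of 2-oxo-3-oxabicyclo[3.1.0]hexane-1-carboxylates to 4-substituted 3-alkoxycarbonyl butyrolactones and the classical benzylation of such β-dicarbonyl lactone enolates in lignan synthesis, here run in sequence in one flask. No ring is closed: the lactone is carried in and the three-membered ring is opened exo to it, which turns C6 into the benzylic CH2 on lactone C4. Lactone C4 is not touched and keeps the R configuration of 35, while the new quaternary C3 is set by approach of 30 anti to the C4 arylmethyl group (substrate control) and is reset in step 20 in any case. The step needs attack at C6 rather than at the bridgehead carbon or the carbonyl groups, which is secured by C6 being the only primary cyclopropane carbon, by the geminal lactone/ester activation and by the soft copper nucleophile at low temperature; C- over O-alkylation is secured by the chelated magnesium enolate and the soft benzylic bromide, and the slight excess of 35 removes aryl-metal before 30 is added.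

Step 20
Reactants: 39 C3-methoxycarbonyl lactone
Product: 40 (3R,4R)-3-{[(2S,3R)-2-[4-(benzyloxy)-3-methoxyphenyl]-3-[(benzyloxy)methyl]-7-methoxy-2,3-dihydro-1-benzofuran-5-yl]methyl}-4-{4-(benzyloxy)-3-[(1R,2S)-3-(benzyloxy)-1-[4-(benzyloxy)-3-methoxyphenyl]-1-[(tert-butyldimethylsilyl)oxy]propan-2-yl]-5-methoxybenzyl}dihydrofuran-2(3H)-one
Conditions: LiCl (5 eq), H2O (2 eq), DMSO, 140 °C
Reagents that add atoms: none
Why: Krapcho dealkoxycarbonylation, in which chloride demethylates the ester, the carboxylate loses CO2 and the lactone enolate is protonated, the hot weakly basic medium letting C3 settle in the more stable 3,4-trans arrangement (3R under control of C4).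

Step 21
Reactants: 40 trans-lactone silyl ether
Product: 41 (3R,4R)-3-{[(2S,3R)-2-[4-(benzyloxy)-3-methoxyphenyl]-3-[(benzyloxy)methyl]-7-methoxy-2,3-dihydro-1-benzofuran-5-yl]methyl}-4-{4-(benzyloxy)-3-[(1R,2S)-3-(benzyloxy)-1-[4-(benzyloxy)-3-methoxyphenyl]-1-hydroxypropan-2-yl]-5-methoxybenzyl}dihydrofuran-2(3H)-one
Conditions: Bu4NF, AcOH, THF, rt
Reagents that add atoms: none
Why: Fluoride-induced desilylation frees the single secondary benzylic alcohol while acetic acid buffers the alkoxide so that the lactone and its trans C3 centre are not disturbed.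

Step 22
Reactants: 41 secondary benzylic alcohol
Product: 42 (3R,4R)-3-{[(2S,3R)-2-[4-(benzyloxy)-3-methoxyphenyl]-3-[(benzyloxy)methyl]-7-methoxy-2,3-dihydro-1-benzofuran-5-yl]methyl}-4-{4-(benzyloxy)-3-[(2S)-3-(benzyloxy)-1-[4-(benzyloxy)-3-methoxyphenyl]-1-oxopropan-2-yl]-5-methoxybenzyl}dihydrofuran-2(3H)-one
Conditions: Dess–Martin periodinane, NaHCO3, CH2Cl2, 0 °C→rt
Reagents that add atoms: none
Why: Dess–Martin oxidation under buffered neutral conditions converts the only free hydroxyl into the aryl ketone without enolizing the adjacent aryl-bearing stereocentre.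

Step 23
Reactants: 42 penta-O-benzyl ketone
Product: 43 (3R,4R)-3-{[(2S,3R)-2-(4-hydroxy-3-methoxyphenyl)-3-(hydroxymethyl)-7-methoxy-2,3-dihydro-1-benzofuran-5-yl]methyl}-4-{4-hydroxy-3-[(2S)-3-hydroxy-1-(4-hydroxy-3-methoxyphenyl)-1-oxopropan-2-yl]-5-methoxybenzyl}dihydrofuran-2(3H)-one
Conditions: H2 (1 atm), Pd/C (10 wt%), EtOAc/MeOH, rt
Reagents that add atoms: none
Why: Catalytic hydrogenolysis cleaves the three aryl and two alkyl benzyl ethers under neutral conditions that should leave the epimerizable α-aryl-β-hydroxy ketone, the lactone and the cyclic benzylic ether untouched.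

**Compound list**

1 | 2-allyl-6-methoxyphenol | C=CCc1cccc(OC)c1O | starting material
2 | 2-allyl-4-bromo-6-methoxyphenol | C=CCc1cc(Br)cc(OC)c1O | intermediate
3 | 1-allyl-2-(benzyloxy)-5-bromo-3-methoxybenzene | C=CCc1cc(Br)cc(OC)c1OCc1ccccc1 | intermediate
4 | 2-[2-(benzyloxy)-5-bromo-3-methoxyphenyl]acetaldehyde | O=CCc1cc(Br)cc(OC)c1OCc1ccccc1 | intermediate
5 | 2-[2-(benzyloxy)-5-bromo-3-methoxyphenyl]acetic acid | OC(=O)Cc1cc(Br)cc(OC)c1OCc1ccccc1 | intermediate
6 | (R)-4-benzyl-1,3-oxazolidin-2-one | O=C1N[C@H](Cc2ccccc2)CO1 | starting material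
7 | 2-[2-(benzyloxy)-5-bromo-3-methoxyphenyl]acetic pivalic anhydride | CC(C)(C)C(=O)OC(=O)Cc1cc(Br)cc(OC)c1OCc1ccccc1 | intermediate
8 | (4R)-4-benzyl-3-{2-[2-(benzyloxy)-5-bromo-3-methoxyphenyl]acetyl}-1,3-oxazolidin-2-one | O=C(Cc1cc(Br)cc(OC)c1OCc1ccccc1)N1[C@H](Cc2ccccc2)COC1=O | intermediate
9 | 4-(benzyloxy)-3-methoxybenzaldehyde | COc1cc(C=O)ccc1OCc1ccccc1 | starting material
10 | (Z)-dibutylboron enolate of 8 | CCCCB(CCCC)O/C(=C\c1cc(Br)cc(OC)c1OCc1ccccc1)N1[C@H](Cc2ccccc2)COC1=O | intermediate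
11 | (4R)-4-benzyl-3-[(2R,3R)-2-[2-(benzyloxy)-5-bromo-3-methoxyphenyl]-3-[4-(benzyloxy)-3-methoxyphenyl]-3-hydroxypropanoyl]-1,3-oxazolidin-2-one | COc1cc([C@H](O)[C@H](C(=O)N3[C@H](Cc4ccccc4)COC3=O)c2cc(Br)cc(OC)c2OCc2ccccc2)ccc1OCc1ccccc1 | intermediate
12 | (4R)-4-benzyl-3-[(2R,3R)-2-[2-(benzyloxy)-5-bromo-3-methoxyphenyl]-3-[4-(benzyloxy)-3-methoxyphenyl]-3-[(tert-butyldimethylsilyl)oxy]propanoyl]-1,3-oxazolidin-2-one | COc1cc([C@H](O[Si](C)(C)C(C)(C)C)[C@H](C(=O)N3[C@H](Cc4ccccc4)COC3=O)c2cc(Br)cc(OC)c2OCc2ccccc2)ccc1OCc1ccccc1 | intermediate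
13 | (2S,3R)-2-[2-(benzyloxy)-5-bromo-3-methoxyphenyl]-3-[4-(benzyloxy)-3-methoxyphenyl]-3-[(tert-butyldimethylsilyl)oxy]propan-1-ol | COc1cc([C@H](O[Si](C)(C)C(C)(C)C)[C@H](CO)c2cc(Br)cc(OC)c2OCc2ccccc2)ccc1OCc1ccccc1 | intermediate
14 | [(1R,2S)-3-(benzyloxy)-2-[2-(benzyloxy)-5-bromo-3-methoxyphenyl]-1-[4-(benzyloxy)-3-methoxyphenyl]propoxy](tert-butyl)dimethylsilane | COc1cc([C@H](O[Si](C)(C)C(C)(C)C)[C@H](COCc3ccccc3)c2cc(Br)cc(OC)c2OCc2ccccc2)ccc1OCc1ccccc1 | intermediate
15 | 1-allyl-5-bromo-3-methoxy-2-(methoxymethoxy)benzene | C=CCc1cc(Br)cc(OC)c1OCOC | intermediate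
16 | 2-[5-bromo-3-methoxy-2-(methoxymethoxy)phenyl]acetaldehyde | O=CCc1cc(Br)cc(OC)c1OCOC | intermediate
17 | 2-[5-bromo-3-methoxy-2-(methoxymethoxy)phenyl]acetic acid | OC(=O)Cc1cc(Br)cc(OC)c1OCOC | intermediate
18 | (S)-4-benzyl-1,3-oxazolidin-2-one | O=C1N[C@@H](Cc2ccccc2)CO1 | starting material
19 | 2-[5-bromo-3-methoxy-2-(methoxymethoxy)phenyl]acetic pivalic anhydride | CC(C)(C)C(=O)OC(=O)Cc1cc(Br)cc(OC)c1OCOC | intermediate
20 | (4S)-4-benzyl-3-{2-[5-bromo-3-methoxy-2-(methoxymethoxy)phenyl]acetyl}-1,3-oxazolidin-2-one | O=C(Cc1cc(Br)cc(OC)c1OCOC)N1[C@@H](Cc2ccccc2)COC1=O | intermediate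
21 | (Z)-dibutylboron enolate of 20 | CCCCB(CCCC)O/C(=C\c1cc(Br)cc(OC)c1OCOC)N1[C@@H](Cc2ccccc2)COC1=O | intermediate
22 | (4S)-4-benzyl-3-[(2S,3S)-3-[4-(benzyloxy)-3-methoxyphenyl]-2-[5-bromo-3-methoxy-2-(methoxymethoxy)phenyl]-3-hydroxypropanoyl]-1,3-oxazolidin-2-one | Brc1cc(OC)c(OCOC)c(c1)[C@H](C(=O)N1[C@@H](Cc2ccccc2)COC1=O)[C@H](O)c1ccc(OCc2ccccc2)c(OC)c1 | intermediate
23 | (1S,2R)-1-[4-(benzyloxy)-3-methoxyphenyl]-2-[5-bromo-3-methoxy-2-(methoxymethoxy)phenyl]propane-1,3-diol | Brc1cc(OC)c(OCOC)c(c1)[C@H](CO)[C@H](O)c1ccc(OCc2ccccc2)c(OC)c1 | intermediate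
24 | (1S,2R)-1-[4-(benzyloxy)-3-methoxyphenyl]-2-(5-bromo-2-hydroxy-3-methoxyphenyl)propane-1,3-diol | Brc1cc(OC)c(O)c(c1)[C@H](CO)[C@H](O)c1ccc(OCc2ccccc2)c(OC)c1 | intermediate
25 | [(2S,3R)-2-[4-(benzyloxy)-3-methoxyphenyl]-5-bromo-7-methoxy-2,3-dihydro-1-benzofuran-3-yl]methanol | Brc1cc(OC)c2c(c1)[C@H](CO)[C@@H](c1ccc(OCc3ccccc3)c(OC)c1)O2 | intermediate
26 | (2S,3R)-2-[4-(benzyloxy)-3-methoxyphenyl]-3-[(benzyloxy)methyl]-5-bromo-7-methoxy-2,3-dihydro-1-benzofuran | Brc1cc(OC)c2c(c1)[C@H](COCc1ccccc1)[C@@H](c1ccc(OCc3ccccc3)c(OC)c1)O2 | intermediate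
27 | 5-lithio analogue of 26 (Li in place of Br) | [Li]c1cc(OC)c2c(c1)[C@H](COCc1ccccc1)[C@@H](c1ccc(OCc3ccccc3)c(OC)c1)O2 | intermediate
28 | (2S,3R)-2-[4-(benzyloxy)-3-methoxyphenyl]-3-[(benzyloxy)methyl]-7-methoxy-2,3-dihydro-1-benzofuran-5-carbaldehyde | O=Cc1cc(OC)c2c(c1)[C@H](COCc1ccccc1)[C@@H](c1ccc(OCc3ccccc3)c(OC)c1)O2 | intermediate
29 | [(2S,3R)-2-[4-(benzyloxy)-3-methoxyphenyl]-3-[(benzyloxy)methyl]-7-methoxy-2,3-dihydro-1-benzofuran-5-yl]methanol | OCc1cc(OC)c2c(c1)[C@H](COCc1ccccc1)[C@@H](c1ccc(OCc3ccccc3)c(OC)c1)O2 | intermediate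
30 | (2S,3R)-2-[4-(benzyloxy)-3-methoxyphenyl]-3-[(benzyloxy)methyl]-5-(bromomethyl)-7-methoxy-2,3-dihydro-1-benzofuran | BrCc1cc(OC)c2c(c1)[C@H](COCc1ccccc1)[C@@H](c1ccc(OCc3ccccc3)c(OC)c1)O2 | intermediate
31 | dimethyl malonate | COC(=O)CC(=O)OC | starting material
32 | (R)-epichlorohydrin, (R)-2-(chloromethyl)oxirane | ClC[C@H]1CO1 | starting material
33 | dimethyl 2-{[(2R)-oxiran-2-yl]methyl}propanedioate | COC(=O)C(C[C@@H]1CO1)C(=O)OC | intermediate
34 | dimethyl (2R)-2-(hydroxymethyl)cyclopropane-1,1-dicarboxylate (sodium alkoxide in the flask) | COC(=O)C1(C[C@H]1CO)C(=O)OC | intermediate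
35 | methyl (1S,5R)-2-oxo-3-oxabicyclo[3.1.0]hexane-1-carboxylate | COC(=O)[C@]12C[C@H]1COC2=O | intermediate
36 | aryllithium from 14 (Li in place of Br) | COc1cc([C@H](O[Si](C)(C)C(C)(C)C)[C@H](COCc3ccccc3)c2cc([Li])cc(OC)c2OCc2ccccc2)ccc1OCc1ccccc1 | intermediate
37 | arylmagnesium bromide from 14 (MgBr in place of Br) | COc1cc([C@H](O[Si](C)(C)C(C)(C)C)[C@H](COCc3ccccc3)c2cc([Mg]Br)cc(OC)c2OCc2ccccc2)ccc1OCc1ccccc1 | intermediate
38 | bromomagnesium enolate of methyl (4R)-4-(arylmethyl)-2-oxotetrahydrofuran-3-carboxylate (aryl = ring-B unit of 14) | COc1cc([C@H](O[Si](C)(C)C(C)(C)C)[C@H](COCc3ccccc3)c2cc(C[C@H]3COC(O[Mg]Br)=C3C(=O)OC)cc(OC)c2OCc2ccccc2)ccc1OCc1ccccc1 | intermediate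
39 | methyl (3R,4R)-3-{[(2S,3R)-2-[4-(benzyloxy)-3-methoxyphenyl]-3-[(benzyloxy)methyl]-7-methoxy-2,3-dihydro-1-benzofuran-5-yl]methyl}-4-{4-(benzyloxy)-3-[(1R,2S)-3-(benzyloxy)-1-[4-(benzyloxy)-3-methoxyphenyl]-1-[(tert-butyldimethylsilyl)oxy]propan-2-yl]-5-methoxybenzyl}-2-oxotetrahydrofuran-3-carboxylate | COc1cc([C@H](O[Si](C)(C)C(C)(C)C)[C@H](COCc3ccccc3)c2cc(C[C@H]3COC(=O)[C@]3(C(=O)OC)Cc3cc(OC)c4c(c3)[C@H](COCc3ccccc3)[C@@H](c3ccc(OCc5ccccc5)c(OC)c3)O4)cc(OC)c2OCc2ccccc2)ccc1OCc1ccccc1 | intermediate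
40 | (3R,4R)-3-{[(2S,3R)-2-[4-(benzyloxy)-3-methoxyphenyl]-3-[(benzyloxy)methyl]-7-methoxy-2,3-dihydro-1-benzofuran-5-yl]methyl}-4-{4-(benzyloxy)-3-[(1R,2S)-3-(benzyloxy)-1-[4-(benzyloxy)-3-methoxyphenyl]-1-[(tert-butyldimethylsilyl)oxy]propan-2-yl]-5-methoxybenzyl}dihydrofuran-2(3H)-one | COc1cc([C@H](O[Si](C)(C)C(C)(C)C)[C@H](COCc3ccccc3)c2cc(C[C@H]3COC(=O)[C@@H]3Cc3cc(OC)c4c(c3)[C@H](COCc3ccccc3)[C@@H](c3ccc(OCc5ccccc5)c(OC)c3)O4)cc(OC)c2OCc2ccccc2)ccc1OCc1ccccc1 | intermediate
41 | (3R,4R)-3-{[(2S,3R)-2-[4-(benzyloxy)-3-methoxyphenyl]-3-[(benzyloxy)methyl]-7-methoxy-2,3-dihydro-1-benzofuran-5-yl]methyl}-4-{4-(benzyloxy)-3-[(1R,2S)-3-(benzyloxy)-1-[4-(benzyloxy)-3-methoxyphenyl]-1-hydroxypropan-2-yl]-5-methoxybenzyl}dihydrofuran-2(3H)-one | COc1cc([C@H](O)[C@H](COCc3ccccc3)c2cc(C[C@H]3COC(=O)[C@@H]3Cc3cc(OC)c4c(c3)[C@H](COCc3ccccc3)[C@@H](c3ccc(OCc5ccccc5)c(OC)c3)O4)cc(OC)c2OCc2ccccc2)ccc1OCc1ccccc1 | intermediate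
42 | (3R,4R)-3-{[(2S,3R)-2-[4-(benzyloxy)-3-methoxyphenyl]-3-[(benzyloxy)methyl]-7-methoxy-2,3-dihydro-1-benzofuran-5-yl]methyl}-4-{4-(benzyloxy)-3-[(2S)-3-(benzyloxy)-1-[4-(benzyloxy)-3-methoxyphenyl]-1-oxopropan-2-yl]-5-methoxybenzyl}dihydrofuran-2(3H)-one | COc1cc(C(=O)[C@H](COCc3ccccc3)c2cc(C[C@H]3COC(=O)[C@@H]3Cc3cc(OC)c4c(c3)[C@H](COCc3ccccc3)[C@@H](c3ccc(OCc5ccccc5)c(OC)c3)O4)cc(OC)c2OCc2ccccc2)ccc1OCc1ccccc1 | intermediate
43 | (3R,4R)-3-{[(2S,3R)-2-(4-hydroxy-3-methoxyphenyl)-3-(hydroxymethyl)-7-methoxy-2,3-dihydro-1-benzofuran-5-yl]methyl}-4-{4-hydroxy-3-[(2S)-3-hydroxy-1-(4-hydroxy-3-methoxyphenyl)-1-oxopropan-2-yl]-5-methoxybenzyl}dihydrofuran-2(3H)-one (CNP0111438.1) | COc1cc(C(=O)[C@H](CO)c2cc(C[C@H]3COC(=O)[C@@H]3Cc3cc(OC)c4c(c3)[C@H](CO)[C@@H](c3ccc(O)c(OC)c3)O4)cc(OC)c2O)ccc1O | target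

**Step count and risks**

Total step count: 23. Longest linear sequence: 15 steps (steps 1, 9–17, 19–23).

Steps most likely to fail:

1. Step 19. The aryl-copper species may add to the carbonyl groups instead of opening the cyclopropane, or the magnesium enolate may be protonated or alkylated on oxygen before C-benzylation, while the benzylic bromide decomposes. The fallback separates the two bond formations and moves the benzylation to a plain lactone enolate. It sets out from 14 and 35: the same ArMgBr/CuI opening is quenched with NH4Cl to give methyl (3S,4R)-4-{4-(benzyloxy)-3-[(1R,2S)-3-(benzyloxy)-1-[4-(benzyloxy)-3-methoxyphenyl]-1-[(tert-butyldimethylsilyl)oxy]propan-2-yl]-5-methoxybenzyl}-2-oxotetrahydrofuran-3-carboxylate F1. Krapcho dealkoxycarbonylation (LiCl, wet DMSO, 140 °C) then gives (4R)-4-{4-(benzyloxy)-3-[(1R,2S)-3-(benzyloxy)-1-[4-(benzyloxy)-3-methoxyphenyl]-1-[(tert-butyldimethylsilyl)oxy]propan-2-yl]-5-methoxybenzyl}dihydrofuran-2(3H)-one F2. Its lithium enolate (LiN(SiMe3)2, THF, −78 °C) is alkylated by 30 anti to the C4 substituent, the classical trans-selective alkylation of β-benzyl butyrolactones, and the route is rejoined at 40.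

2. Step 20. Demethylation at the hindered quaternary ester may be slower than thermal degradation at 140 °C (loss of the silyl ether followed by ionization of the benzylic position, or halide-induced cleavage). The fallback unmasks the acid hydrolytically and decarboxylates it at lower temperature. It sets out from 39: KOH in EtOH/H2O at 70 °C opens the lactone and hydrolyses the ester, and acidification with KHSO4 at 0 °C re-closes the ring to (3R,4R)-3-{[(2S,3R)-2-[4-(benzyloxy)-3-methoxyphenyl]-3-[(benzyloxy)methyl]-7-methoxy-2,3-dihydro-1-benzofuran-5-yl]methyl}-4-{4-(benzyloxy)-3-[(1R,2S)-3-(benzyloxy)-1-[4-(benzyloxy)-3-methoxyphenyl]-1-[(tert-butyldimethylsilyl)oxy]propan-2-yl]-5-methoxybenzyl}-2-oxotetrahydrofuran-3-carboxylic acid F3. Heating F3 in toluene at 100 °C should decarboxylate it, a catalytic amount of DBU then equilibrates C3 to trans, and the route is rejoined at 40.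

3. Step 23. Hydrogenolysis of the two slower alkyl benzyl ethers may be overtaken by reduction of the aryl ketone or by opening of the benzylic C2–O bond of the dihydrobenzofuran. The fallback replaces hydrogenation by Lewis-acid debenzylation with a cation scavenger. It sets out from 42: BCl3 and pentamethylbenzene in CH2Cl2 at −78 °C, followed by a methanol quench, should cleave all five benzyl ethers, and the route is rejoined directly at 43. This fallback passes through no new compound (F0).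

**Further compounds**

F1 | step 19 | methyl (3S,4R)-4-{4-(benzyloxy)-3-[(1R,2S)-3-(benzyloxy)-1-[4-(benzyloxy)-3-methoxyphenyl]-1-[(tert-butyldimethylsilyl)oxy]propan-2-yl]-5-methoxybenzyl}-2-oxotetrahydrofuran-3-carboxylate | COc1cc([C@H](O[Si](C)(C)C(C)(C)C)[C@H](COCc3ccccc3)c2cc(C[C@H]3COC(=O)[C@@H]3C(=O)OC)cc(OC)c2OCc2ccccc2)ccc1OCc1ccccc1
F2 | step 19 | (4R)-4-{4-(benzyloxy)-3-[(1R,2S)-3-(benzyloxy)-1-[4-(benzyloxy)-3-methoxyphenyl]-1-[(tert-butyldimethylsilyl)oxy]propan-2-yl]-5-methoxybenzyl}dihydrofuran-2(3H)-one | COc1cc([C@H](O[Si](C)(C)C(C)(C)C)[C@H](COCc3ccccc3)c2cc(C[C@H]3COC(=O)C3)cc(OC)c2OCc2ccccc2)ccc1OCc1ccccc1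
F3 | step 20 | (3R,4R)-3-{[(2S,3R)-2-[4-(benzyloxy)-3-methoxyphenyl]-3-[(benzyloxy)methyl]-7-methoxy-2,3-dihydro-1-benzofuran-5-yl]methyl}-4-{4-(benzyloxy)-3-[(1R,2S)-3-(benzyloxy)-1-[4-(benzyloxy)-3-methoxyphenyl]-1-[(tert-butyldimethylsilyl)oxy]propan-2-yl]-5-methoxybenzyl}-2-oxotetrahydrofuran-3-carboxylic acid | COc1cc([C@H](O[Si](C)(C)C(C)(C)C)[C@H](COCc3ccccc3)c2cc(C[C@H]3COC(=O)[C@]3(C(=O)O)Cc3cc(OC)c4c(c3)[C@H](COCc3ccccc3)[C@@H](c3ccc(OCc5ccccc5)c(OC)c3)O4)cc(OC)c2OCc2ccccc2)ccc1OCc1ccccc1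
F0 | step 23 | none | none
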